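**Retrosynthetic overview**

- 15 ⇐ 14 (loss of one silyl group) ⇐ acyclic (E)-enol tosylate 11: the strategic disconnection is the C4–C4a bond, combined with a 1,2-shift of C1 along ring A.
- Enabling feature: ring A is a syringyl (4-hydroxy-3,5-dimethoxyphenyl) unit that holds C4 on the carbon para to its hydroxyl (C4a) and C1 on the next carbon (C8a), and C1 also bears a second syringyl ring (ring C) through its para carbon. C1 can therefore come from a non-stereogenic CH(syringyl)2 group: C4 attacks one ring at its ipso carbon, and C1, made ionisable by the 4-hydroxy group of the other ring, slides from C4a to C8a.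
- 11 ⇐ ester 8 (α-formylation, (E)-enol tosylation) ⇐ aldehyde 6, from catalytic asymmetric 1,6-addition of methyl 4-oxobutanoate (4) to the symmetrical p-quinone methide 5 (from 2,6-dimethoxyphenol, 4-(hydroxymethyl)-2,6-dimethoxyphenol and DDQ); this sets C2, the only stereocentre carried into the key step.
- Ring order: no ring is built before step 7; there the C4–C4a bond first closes a spiro five-membered ring, which is expanded in the same flask to six-membered ring B while C1 is set trans to C2 from either C1 epimer.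

Key step: step 7

Remark: C1–C4, C4a and C8a are the positions of the dihydronaphthalene core of 15 (C1 aryl-bearing, C2 CH2OH-bearing, C3 ester-bearing, C4 vinylic CH) and label the same carbons in all precursors; ring A is the fused benzene ring, ring B the new carbocycle, ring C the aryl group on C1; TBS = tert-butyldimethylsilyl, Ts = 4-methylbenzenesulfonyl; 1, 2, 4 and both enantiomers of the prolinol silyl ether catalyst are taken as commercial.

Step 1
Reactants: 1 2,6-dimethoxyphenol; 2 4-(hydroxymethyl)-2,6-dimethoxyphenol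
Product: 3 4,4'-methylenebis(2,6-dimethoxyphenol)
Conditions: 1 (3 equiv), 2 added slowly, TsOH·H2O (10 mol%), MeCN, 50 °C; excess 1 recovered
Reagents that add atoms: none
Why: Acid-catalysed Friedel–Crafts benzylation: loss of water from the p-hydroxybenzyl alcohol 2 gives a p-quinone methide (benzyl cation equivalent) that the excess of 1 should capture at the carbon para to its hydroxyl group, the most nucleophilic position because both ortho positions carry methoxy groups; no stereocentre is formed.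

Step 2
Reactants: 3 4,4'-methylenebis(2,6-dimethoxyphenol); 4 methyl 4-oxobutanoate
Product: 7 methyl (3S)-3-(hydroxymethyl)-4,4-bis(4-hydroxy-3,5-dimethoxyphenyl)butanoate, via quinone methide 5 (not isolated), via aldehyde 6 (not isolated)
Conditions: DDQ (1.0 equiv), CH2Cl2, 0 °C, DDQH2 filtered off; 4 (2 equiv), (R)-2-[diphenyl(trimethylsilyloxy)methyl]pyrrolidine (20 mol%), PhCO2H (20 mol%), CH2Cl2, 0 °C; then NaBH4, MeOH, −40 °C, pH 7 buffer
Reagents that add atoms: none
Why: DDQ should take hydride from the doubly benzylic CH2 group to give p-quinone methide 5 (benzylic dehydrogenation), the enamine of 4 should add to its exocyclic carbon (organocatalytic asymmetric 1,6-conjugate addition) on the face left open by the diphenyl(silyloxy)methyl group, which sets C2 as (S) with the (R)-catalyst while rearomatisation makes the two aryl groups identical so that C1 stays non-stereogenic, and NaBH4 reduces the aldehyde at once so that C2 cannot epimerise.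

Step 3
Reactants: 7 methyl (3S)-3-(hydroxymethyl)-4,4-bis(4-hydroxy-3,5-dimethoxyphenyl)butanoate
Product: 8 methyl (3S)-3-{[(tert-butyldimethylsilyl)oxy]methyl}-4,4-bis{4-[(tert-butyldimethylsilyl)oxy]-3,5-dimethoxyphenyl}butanoate
Conditions: TBSCl (4 equiv), imidazole (8 equiv), DMF, 0 °C → rt, run at once on crude 7
Reagents that add atoms: tert-butyldimethylsilyl chloride, CC(C)(C)[Si](C)(C)Cl
Why: Standard silylation of the primary alcohol and both phenols, run immediately so that O-silylation outruns lactonisation of the γ-hydroxy ester; C2 is not touched.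

Step 4
Reactants: 8 methyl (3S)-3-{[(tert-butyldimethylsilyl)oxy]methyl}-4,4-bis{4-[(tert-butyldimethylsilyl)oxy]-3,5-dimethoxyphenyl}butanoate
Product: 9 methyl (3R)-3-{[(tert-butyldimethylsilyl)oxy]methyl}-4,4-bis{4-[(tert-butyldimethylsilyl)oxy]-3,5-dimethoxyphenyl}-2-formylbutanoate (largely as its 2-(hydroxymethylidene) enol; C3 of the core undefined)
Conditions: LiN(iPr)2 (2.2 equiv), THF, −78 °C; HCO2Me (5 equiv), −78 → 0 °C; aq. NH4Cl
Reagents that add atoms: methyl formate, COC=O
Why: Crossed Claisen condensation (α-formylation): C3 is the only enolisable position and methyl formate cannot enolise, and C2 is not α to a carbonyl group, so it keeps its configuration (its descriptor changes from S to R only because C3 gains priority).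

Step 5
Reactants: 9 methyl (3R)-3-{[(tert-butyldimethylsilyl)oxy]methyl}-4,4-bis{4-[(tert-butyldimethylsilyl)oxy]-3,5-dimethoxyphenyl}-2-formylbutanoate
Product: 10 methyl (2E,3R)-3-{[(tert-butyldimethylsilyl)oxy]methyl}-4,4-bis{4-[(tert-butyldimethylsilyl)oxy]-3,5-dimethoxyphenyl}-2-{[(4-methylbenzenesulfonyl)oxy]methylidene}butanoate
Conditions: TsCl (1.5 equiv), N-methylimidazole (1.5 equiv), Et3N (1.5 equiv), CH2Cl2, −10 °C
Reagents that add atoms: 4-methylbenzenesulfonyl chloride, Cc1ccc(cc1)S(=O)(=O)Cl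
Why: O-Sulfonylation of the enol under non-chelating amine conditions, which for α-formyl esters should give the (E)-enol tosylate (OTs trans to the ester and cis to C2), the geometry that later places palladium next to the aryl groups.

Step 6
Reactants: 10 methyl (2E,3R)-3-{[(tert-butyldimethylsilyl)oxy]methyl}-4,4-bis{4-[(tert-butyldimethylsilyl)oxy]-3,5-dimethoxyphenyl}-2-{[(4-methylbenzenesulfonyl)oxy]methylidene}butanoate
Product: 11 methyl (2E,3R)-3-{[(tert-butyldimethylsilyl)oxy]methyl}-4,4-bis(4-hydroxy-3,5-dimethoxyphenyl)-2-{[(4-methylbenzenesulfonyl)oxy]methylidene}butanoate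
Conditions: KHF2 (2.5 equiv), MeOH, rt
Reagents that add atoms: none
Why: Chemoselective desilylation: bifluoride in methanol cleaves aryl silyl ethers far faster than primary alkyl silyl ethers, which frees both phenols needed in step 7 and should leave the enol tosylate, the ester and the alkyl OTBS group untouched.

Step 7
Reactants: 11 methyl (2E,3R)-3-{[(tert-butyldimethylsilyl)oxy]methyl}-4,4-bis(4-hydroxy-3,5-dimethoxyphenyl)-2-{[(4-methylbenzenesulfonyl)oxy]methylidene}butanoate
Product: 14 methyl (1S,2R)-2-{[(tert-butyldimethylsilyl)oxy]methyl}-7-hydroxy-1-(4-hydroxy-3,5-dimethoxyphenyl)-6,8-dimethoxy-1,2-dihydronaphthalene-3-carboxylate, via spirodienone 12 (not isolated), via quinone methide 13 (not isolated)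
Conditions: Pd2(dba)3 (2.5 mol%), XPhos (7.5 mol%), K3PO4 (3 equiv), 1,4-dioxane (0.01 M), 90 °C
Reagents that add atoms: none
Why: Proposed new method: zerovalent palladium should insert into the C4–OTs bond and the para carbon (C4a) of one syringyl phenoxide should then bind the divalent palladium centre, so that reductive elimination from the six-membered palladacycle forms the C4–C4a bond and closes the five-membered ring of spirodienone 12 (ipso closure of the Ar1-5 type); the closest known reactions are the palladium-catalysed arylative, and alkyne-derived vinylative, dearomatisations of para-substituted phenols to spirocyclohexadienones. The phenoxide of ring C should next expel the dienone carbon from C1 (Grob-type vinylogous retro-Michael fragmentation that rearomatises ring A) to give p-quinone methide 13, in which ring A sits on C4 cis to C2, and C8a of ring A, ortho and para to two methoxy groups, should add to C1 in a 6-exo-trig Friedel–Crafts-type 1,6-addition, the closure known from the conversion of sinapate dehydrodimers into trans-1-aryl-1,2-dihydronaphthalenes; in sum C1 shifts from C4a to C8a and the spiro five-membered ring is expanded to six-membered ring B. C1 becomes a stereocentre only in this last closure from the planar quinone methide, so both C1 epimers of 12 (either diastereotopic syringyl ring may be attacked) are funnelled into one product, and C2 controls it: ring C goes pseudoaxial to avoid the C8 methoxy group and CH2OTBS pseudoaxial to avoid A(1,2) strain with the ester, which is the 1,2-trans (1S,2R) arrangement. The selectivity needed is attack at the ipso carbon instead of the neighbouring CH carbons, which would give the 5,7-dimethoxy-6-hydroxy isomer; it is secured by the free phenoxide, whose carbon nucleophilicity is concentrated at the para position because both ortho positions carry methoxy groups, and by the (E) geometry that holds palladium cis to C2. No bond to C2 is made or broken.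

Step 8
Reactants: 14 methyl (1S,2R)-2-{[(tert-butyldimethylsilyl)oxy]methyl}-7-hydroxy-1-(4-hydroxy-3,5-dimethoxyphenyl)-6,8-dimethoxy-1,2-dihydronaphthalene-3-carboxylate
Product: 15 methyl (1S,2R)-7-hydroxy-1-(4-hydroxy-3,5-dimethoxyphenyl)-2-(hydroxymethyl)-6,8-dimethoxy-1,2-dihydronaphthalene-3-carboxylate
Conditions: HF·pyridine, pyridine/THF, 0 °C → rt
Reagents that add atoms: none
Why: Fluoride-induced Si–O cleavage under pyridine-buffered conditions should release the primary alcohol without acid- or base-catalysed lactonisation onto the neighbouring ester and without touching C1 or C2.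

**Compound list**

1 | 2,6-dimethoxyphenol | COc1cccc(OC)c1O | starting material
2 | 4-(hydroxymethyl)-2,6-dimethoxyphenol | COc1cc(CO)cc(OC)c1O | starting material
3 | 4,4'-methylenebis(2,6-dimethoxyphenol) | COc1cc(Cc2cc(OC)c(O)c(OC)c2)cc(OC)c1O | intermediate
4 | methyl 4-oxobutanoate | COC(=O)CCC=O | starting material
5 | 4-[(4-hydroxy-3,5-dimethoxyphenyl)methylidene]-2,6-dimethoxycyclohexa-2,5-dien-1-one | COC1=CC(=Cc2cc(OC)c(O)c(OC)c2)C=C(OC)C1=O | intermediate
6 | methyl (3S)-3-formyl-4,4-bis(4-hydroxy-3,5-dimethoxyphenyl)butanoate | COC(=O)C[C@H](C=O)C(c1cc(OC)c(O)c(OC)c1)c1cc(OC)c(O)c(OC)c1 | intermediate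
7 | methyl (3S)-3-(hydroxymethyl)-4,4-bis(4-hydroxy-3,5-dimethoxyphenyl)butanoate | COC(=O)C[C@H](CO)C(c1cc(OC)c(O)c(OC)c1)c1cc(OC)c(O)c(OC)c1 | intermediate
8 | methyl (3S)-3-{[(tert-butyldimethylsilyl)oxy]methyl}-4,4-bis{4-[(tert-butyldimethylsilyl)oxy]-3,5-dimethoxyphenyl}butanoate | COC(=O)C[C@H](CO[Si](C)(C)C(C)(C)C)C(c1cc(OC)c(O[Si](C)(C)C(C)(C)C)c(OC)c1)c1cc(OC)c(O[Si](C)(C)C(C)(C)C)c(OC)c1 | intermediate
9 | methyl (3R)-3-{[(tert-butyldimethylsilyl)oxy]methyl}-4,4-bis{4-[(tert-butyldimethylsilyl)oxy]-3,5-dimethoxyphenyl}-2-formylbutanoate | COC(=O)C(C=O)[C@H](CO[Si](C)(C)C(C)(C)C)C(c1cc(OC)c(O[Si](C)(C)C(C)(C)C)c(OC)c1)c1cc(OC)c(O[Si](C)(C)C(C)(C)C)c(OC)c1 | intermediate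
10 | methyl (2E,3R)-3-{[(tert-butyldimethylsilyl)oxy]methyl}-4,4-bis{4-[(tert-butyldimethylsilyl)oxy]-3,5-dimethoxyphenyl}-2-{[(4-methylbenzenesulfonyl)oxy]methylidene}butanoate | COC(=O)/C(=C/OS(=O)(=O)c1ccc(C)cc1)[C@H](CO[Si](C)(C)C(C)(C)C)C(c1cc(OC)c(O[Si](C)(C)C(C)(C)C)c(OC)c1)c1cc(OC)c(O[Si](C)(C)C(C)(C)C)c(OC)c1 | intermediate
11 | methyl (2E,3R)-3-{[(tert-butyldimethylsilyl)oxy]methyl}-4,4-bis(4-hydroxy-3,5-dimethoxyphenyl)-2-{[(4-methylbenzenesulfonyl)oxy]methylidene}butanoate | COC(=O)/C(=C/OS(=O)(=O)c1ccc(C)cc1)[C@H](CO[Si](C)(C)C(C)(C)C)C(c1cc(OC)c(O)c(OC)c1)c1cc(OC)c(O)c(OC)c1 | intermediate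
12 | methyl (3R)-3-{[(tert-butyldimethylsilyl)oxy]methyl}-4-(4-hydroxy-3,5-dimethoxyphenyl)-7,9-dimethoxy-8-oxospiro[4.5]deca-1,6,9-triene-2-carboxylate (both C4 epimers) | COC(=O)C1=CC2(C=C(OC)C(=O)C(OC)=C2)C(c2cc(OC)c(O)c(OC)c2)[C@H]1CO[Si](C)(C)C(C)(C)C | intermediate
13 | methyl (2E,3R)-3-{[(tert-butyldimethylsilyl)oxy]methyl}-4-(3,5-dimethoxy-4-oxocyclohexa-2,5-dien-1-ylidene)-2-[(4-hydroxy-3,5-dimethoxyphenyl)methylidene]butanoate | COC(=O)/C(=C/c1cc(OC)c(O)c(OC)c1)[C@H](CO[Si](C)(C)C(C)(C)C)C=C1C=C(OC)C(=O)C(OC)=C1 | intermediate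
14 | methyl (1S,2R)-2-{[(tert-butyldimethylsilyl)oxy]methyl}-7-hydroxy-1-(4-hydroxy-3,5-dimethoxyphenyl)-6,8-dimethoxy-1,2-dihydronaphthalene-3-carboxylate | COC(=O)C1=Cc2cc(OC)c(O)c(OC)c2[C@H](c2cc(OC)c(O)c(OC)c2)[C@H]1CO[Si](C)(C)C(C)(C)C | intermediate
15 | methyl (1S,2R)-7-hydroxy-1-(4-hydroxy-3,5-dimethoxyphenyl)-2-(hydroxymethyl)-6,8-dimethoxy-1,2-dihydronaphthalene-3-carboxylate | COC(=O)C1=Cc2cc(OC)c(O)c(OC)c2[C@H](c2cc(OC)c(O)c(OC)c2)[C@H]1CO | target

Total step count: 8. Longest linear sequence: 8 steps (1 → 15).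

**Steps most likely to fail**

Step 7 (bears the label). What may go wrong:
- the vinylpalladium intermediate may not be captured at the ipso carbon;
- a phenoxide oxygen may add to the tosyloxyacrylate of another molecule (addition–elimination, oligomers);
- quinone methide 13 may lose the C2 proton to a conjugated diene faster than it cyclises.

Fallback, known chemistry, sets out from 2 and rejoins at 15: the aryl shift is given up and the same C4–C4a bond is closed by a 6-endo Mizoroki–Heck reaction of a ring A bromide. 2 is condensed (cat. TsOH, MeCN) with an excess of commercial 4-bromo-2,6-dimethoxyphenol, whose only free positions are ortho and para to methoxy, to give the diarylmethane F1. DDQ should oxidise it to the unsymmetrical quinone methide F2. The protocol of step 2 with 4 (same catalyst, then NaBH4) should give, after removal of the C1 epimer by chromatography, the hydroxy ester F3. TBSCl and imidazole give the tris(silyl ether) F4. LiN(iPr)2 and dimethylmethylideneammonium iodide give the Mannich base F5, MeI its ammonium iodide F6, and DBU the acrylate F7. Pd(OAc)2, P(o-tol)3 and Et3N in DMF at 100 °C should close ring B to the cyclised tris(silyl ether) F8, because the α-substituent of the acrylate leaves no β-hydrogen for the 5-exo mode. HF·pyridine then gives 15.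

Step 2. What may go wrong: the unhindered quinone methide 5 may over-oxidise or self-condense before it is trapped, and a slow enamine addition to this donor-stabilised acceptor may let the uncatalysed background reaction and aldehyde self-aldolisation erode the enantioselectivity.

Fallback, sets out from 3 and rejoins at 8: C2 is set by a chiral auxiliary instead of the amine catalyst. 3 is silylated (TBSCl, imidazole) to the bis(silyl ether) F9, which DDQ in CH2Cl2/MeOH should oxidise to the diarylmethyl methyl ether F10. Commercial methyl 4-chloro-4-oxobutanoate acylates (4R)-4-(propan-2-yl)-1,3-thiazolidine-2-thione to the N-acyl thiazolidinethione F11. Its titanium enolate (TiCl4, iPr2NEt, CH2Cl2, −78 °C) is alkylated by the diarylmethyl cation released from F10 (SN1-type enolate alkylation on the face away from the isopropyl group) to give the adduct F12. NaBH4 in THF/H2O removes the auxiliary reductively and leaves the methyl ester, giving the hydroxy ester F13, which TBSCl and imidazole convert into 8.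

Step 3. What may go wrong: the γ-hydroxy ester 7 may cyclise to the γ-lactone by intramolecular transesterification faster than it is silylated, which removes the ester needed in step 4.

Fallback, sets out from 7 and rejoins at 8: the lactone is accepted as a temporary ring. 7 is lactonised on purpose (cat. TsOH, toluene) to the lactone F14, which can be crystallised. LiOH in THF/H2O opens it to the lithium salt of the hydroxy acid F15, which is dried and silylated exhaustively (TBSCl, imidazole, DMF) to the silyl ester F16. Aqueous AcOH in THF hydrolyses only the silyl ester to the acid F17, and TMSCHN2 in toluene/MeOH gives 8.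

**Further compounds**

F1 | step 7 | 4-bromo-3-[(4-hydroxy-3,5-dimethoxyphenyl)methyl]-2,6-dimethoxyphenol | COc1cc(Br)c(Cc2cc(OC)c(O)c(OC)c2)c(OC)c1O
F2 | step 7 | 4-[(6-bromo-3-hydroxy-2,4-dimethoxyphenyl)methylidene]-2,6-dimethoxycyclohexa-2,5-dien-1-one | COC1=CC(=Cc2c(Br)cc(OC)c(O)c2OC)C=C(OC)C1=O
F3 | step 7 | methyl (3S,4S)-4-(6-bromo-3-hydroxy-2,4-dimethoxyphenyl)-3-(hydroxymethyl)-4-(4-hydroxy-3,5-dimethoxyphenyl)butanoate | COC(=O)C[C@@H]([C@H](c1c(Br)cc(OC)c(O)c1OC)c1cc(OC)c(O)c(OC)c1)CO
F4 | step 7 | methyl (3S,4S)-4-{6-bromo-3-[(tert-butyldimethylsilyl)oxy]-2,4-dimethoxyphenyl}-3-{[(tert-butyldimethylsilyl)oxy]methyl}-4-{4-[(tert-butyldimethylsilyl)oxy]-3,5-dimethoxyphenyl}butanoate | COC(=O)C[C@@H]([C@H](c1c(Br)cc(OC)c(O[Si](C)(C)C(C)(C)C)c1OC)c1cc(OC)c(O[Si](C)(C)C(C)(C)C)c(OC)c1)CO[Si](C)(C)C(C)(C)C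
F5 | step 7 | methyl (3R,4S)-4-{6-bromo-3-[(tert-butyldimethylsilyl)oxy]-2,4-dimethoxyphenyl}-3-{[(tert-butyldimethylsilyl)oxy]methyl}-4-{4-[(tert-butyldimethylsilyl)oxy]-3,5-dimethoxyphenyl}-2-[(dimethylamino)methyl]butanoate (C2 epimers) | COC(=O)C(CN(C)C)[C@@H]([C@H](c1c(Br)cc(OC)c(O[Si](C)(C)C(C)(C)C)c1OC)c1cc(OC)c(O[Si](C)(C)C(C)(C)C)c(OC)c1)CO[Si](C)(C)C(C)(C)C
F6 | step 7 | N,N,N-trimethylammonium iodide of F5 | [I-].COC(=O)C(C[N+](C)(C)C)[C@@H]([C@H](c1c(Br)cc(OC)c(O[Si](C)(C)C(C)(C)C)c1OC)c1cc(OC)c(O[Si](C)(C)C(C)(C)C)c(OC)c1)CO[Si](C)(C)C(C)(C)C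
F7 | step 7 | methyl (3R,4S)-4-{6-bromo-3-[(tert-butyldimethylsilyl)oxy]-2,4-dimethoxyphenyl}-3-{[(tert-butyldimethylsilyl)oxy]methyl}-4-{4-[(tert-butyldimethylsilyl)oxy]-3,5-dimethoxyphenyl}-2-methylidenebutanoate | COC(=O)C(=C)[C@@H]([C@H](c1c(Br)cc(OC)c(O[Si](C)(C)C(C)(C)C)c1OC)c1cc(OC)c(O[Si](C)(C)C(C)(C)C)c(OC)c1)CO[Si](C)(C)C(C)(C)C
F8 | step 7 | methyl (1S,2R)-7-[(tert-butyldimethylsilyl)oxy]-2-{[(tert-butyldimethylsilyl)oxy]methyl}-1-{4-[(tert-butyldimethylsilyl)oxy]-3,5-dimethoxyphenyl}-6,8-dimethoxy-1,2-dihydronaphthalene-3-carboxylate | COC(=O)C1=Cc2cc(OC)c(O[Si](C)(C)C(C)(C)C)c(OC)c2[C@H](c2cc(OC)c(O[Si](C)(C)C(C)(C)C)c(OC)c2)[C@H]1CO[Si](C)(C)C(C)(C)C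
F9 | step 2 | bis{4-[(tert-butyldimethylsilyl)oxy]-3,5-dimethoxyphenyl}methane | COc1cc(Cc2cc(OC)c(O[Si](C)(C)C(C)(C)C)c(OC)c2)cc(OC)c1O[Si](C)(C)C(C)(C)C
F10 | step 2 | bis{4-[(tert-butyldimethylsilyl)oxy]-3,5-dimethoxyphenyl}methyl methyl ether | COC(c1cc(OC)c(O[Si](C)(C)C(C)(C)C)c(OC)c1)c1cc(OC)c(O[Si](C)(C)C(C)(C)C)c(OC)c1
F11 | step 2 | methyl 4-oxo-4-[(4R)-4-(propan-2-yl)-2-sulfanylidene-1,3-thiazolidin-3-yl]butanoate | COC(=O)CCC(=O)N1[C@H](C(C)C)CSC1=S
F12 | step 2 | methyl (3S)-4,4-bis{4-[(tert-butyldimethylsilyl)oxy]-3,5-dimethoxyphenyl}-3-{[(4R)-4-(propan-2-yl)-2-sulfanylidene-1,3-thiazolidin-3-yl]carbonyl}butanoate | COC(=O)C[C@H](C(=O)N1[C@H](C(C)C)CSC1=S)C(c1cc(OC)c(O[Si](C)(C)C(C)(C)C)c(OC)c1)c1cc(OC)c(O[Si](C)(C)C(C)(C)C)c(OC)c1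
F13 | step 2 | methyl (3S)-4,4-bis{4-[(tert-butyldimethylsilyl)oxy]-3,5-dimethoxyphenyl}-3-(hydroxymethyl)butanoate | COC(=O)C[C@H](CO)C(c1cc(OC)c(O[Si](C)(C)C(C)(C)C)c(OC)c1)c1cc(OC)c(O[Si](C)(C)C(C)(C)C)c(OC)c1
F14 | step 3 | (4S)-4-[bis(4-hydroxy-3,5-dimethoxyphenyl)methyl]oxolan-2-one | O=C1C[C@H](CO1)C(c1cc(OC)c(O)c(OC)c1)c1cc(OC)c(O)c(OC)c1
F15 | step 3 | (3S)-3-(hydroxymethyl)-4,4-bis(4-hydroxy-3,5-dimethoxyphenyl)butanoic acid (handled as its lithium salt) | OC(=O)C[C@H](CO)C(c1cc(OC)c(O)c(OC)c1)c1cc(OC)c(O)c(OC)c1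
F16 | step 3 | tert-butyldimethylsilyl (3S)-3-{[(tert-butyldimethylsilyl)oxy]methyl}-4,4-bis{4-[(tert-butyldimethylsilyl)oxy]-3,5-dimethoxyphenyl}butanoate | CC(C)(C)[Si](C)(C)OC(=O)C[C@H](CO[Si](C)(C)C(C)(C)C)C(c1cc(OC)c(O[Si](C)(C)C(C)(C)C)c(OC)c1)c1cc(OC)c(O[Si](C)(C)C(C)(C)C)c(OC)c1
F17 | step 3 | (3S)-3-{[(tert-butyldimethylsilyl)oxy]methyl}-4,4-bis{4-[(tert-butyldimethylsilyl)oxy]-3,5-dimethoxyphenyl}butanoic acid | OC(=O)C[C@H](CO[Si](C)(C)C(C)(C)C)C(c1cc(OC)c(O[Si](C)(C)C(C)(C)C)c(OC)c1)c1cc(OC)c(O[Si](C)(C)C(C)(C)C)c(OC)c1
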